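Readings and results are simulated on assumed constants; noise was put on by code.

1. The violet run has the recipe of north. Its first reading, taken as a straight line from the start, gave Q a starting rate of 0.108 d⁻¹ as a fraction of the D charged, and its last reading held Q at 10 % while E had grown to 70 %. Dividing the two gave 0.926 d. I call this the working window of G, the time the starting rate of Q needs to make the Q standing at the end. Each of these readings carries 2 percentage points.

| flask | D | G | remark | time |
|---|---|---|---|---|
| violet | 0.10 M | 0.90 equiv | run made earlier |  |
| red | 0.10 M | 1.3 equiv | run made earlier |  |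
| grey | 0.10 M | 2 equiv | run made earlier |  |
| blue | 0.15 M | 0.90 equiv | run made earlier |  |
| east | 0.10 M (fed, over 8.0 d) | 0.900 equiv | all else is in the flask from the start; the feed brings no volume worth counting | 10 d |
| north-west | 0.10 M | 0.900 equiv (in portions, 2, over 8.0 d) | first portion at the start, last at 8.0 d | 10 d |
| north | 0.10 M | 0.900 equiv | everything together at the start | 10 d |
| west | 0.10 M | 0.900 equiv (fed, over 8.0 d) | all else is in the flask from the start; the feed brings no volume worth counting | 10 d |

| run | time / d | Q / % | E / % |
|---|---|---|---|
| violet | 0.833 | 9 | 21 |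
| violet | 1.25 | 10 | 23 |
| violet | 1.67 | 14 | 32 |
| violet | 3.00 | 10 | 47 |
| violet | 4.00 | 13 | 53 |
| violet | 6.00 | 13 | 64 |
| violet | 10.0 | 10 | 70 |
| red | 0.625 | 10 | 16 |
| red | 1.04 | 12 | 27 |
| red | 1.67 | 10 | 32 |
| red | 2.50 | 11 | 38 |
| red | 3.00 | 11 | 42 |
| red | 5.00 | 13 | 57 |
| red | 8.00 | 11 | 66 |
| grey | 0.625 | 12 | 14 |
| grey | 1.04 | 14 | 23 |
| grey | 1.67 | 15 | 28 |
| grey | 2.50 | 15 | 37 |
| grey | 3.00 | 18 | 44 |
| grey | 5.00 | 20 | 52 |
| grey | 8.00 | 16 | 60 |
| blue | 0.625 | 7 | 14 |
| blue | 2.08 | 13 | 34 |
| blue | 4.00 | 9 | 48 |
| blue | 6.00 | 7 | 60 |
| blue | 8.00 | 10 | 63 |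

(readings scatter by 2 percentage points)



- the flask with the highest share of Q in Q plus E ("all alike" if they lie within 1.5 percentage points) (east / north-west / north / west / all alike)
- share of Q in Q plus E at the end, east
- share of Q in Q plus E at the end, north-west
- share of Q in Q plus E at the end, north
- share of Q in Q plus E at the end, west

2. The share asked for is the selectivity. I solved east at both ends. With a window as long as the feed, D meets working G throughout, and I took the Q of east as the Q of violet's last reading. With a short window, the Q of violet shrinks to the fraction of the feed that has entered within the window. I joined the ends by letting Q grow with that fraction up to 1.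

3. I then turned the question round. On my joined line, east came level with north where the window reached the feed time. The window read from violet was shorter than 8.0 d, and the fraction came to 0.116.

4. Taking Q plus E from violet's last reading, I reckoned north at 12.5 % and east at 1.45 %, so in my reckoning north stood higher. I did not reckon the two flasks fed with G.

5. The forecast differs from my reckoning. It named east, with east 20 % (14 % to 32 %), north-west 8 % (5 % to 12 %), north 13 % (10.5 % to 16 %) and west 7 % (4 % to 11 %). Its ground for east was: “East keeps G full”.

6. The flasks gave north as highest, with east 5.65 %, north-west 9.52 %, north 13.1 % and west 9.59 %.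

    D + G → Q (k = 0.110 M⁻¹ h⁻¹)
    D → E (k = 0.0110 h⁻¹)
    2 G → L (k = 0.340 M⁻¹ h⁻¹)
    D → J (k = 3.40 × 10⁻⁵ h⁻¹)
    D + Q → Z (k = 0.130 M⁻¹ h⁻¹)

7. East ended with Q at 4.11 %, against my 1.16 %. The neighbour is north with G cut to 0.230 equiv. For it I scaled violet's starting rate by the charge of G and held the window at 0.926 d, which gave Q of 2.56 %. The neighbour held 4.78 %, so its window, read the same way, came to 1.73 d, longer than violet's. Its share of Q in Q plus E was 5.49 %.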